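The acylcyclohexene is read as an aldol condensation product (C1=C2, C1 being the α-carbon of the coumarin C8 ketone) whose aldehyde arm comes from a Claisen rearrangement (C3–C4). In one flask, an open-chain aryl ketone carrying a 2-substituted allyl vinyl ether rearranges, and the liberated aldehyde condenses with the ketone methylene, closing the ring onto the complete coumarin. The step exploits the enone C1=C2 next to the unfunctionalised C3–C4 ethano unit. C5 passes through as an exocyclic methylene and is hydrogenated afterwards to the cis methyl group. C6 and the carbinol centre come from (S)-lactaldehyde and a cuprate addition.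

Key step: step 9

Remark: (S)-2-(tert-butyldimethylsilyloxy)propanal is taken as a purchasable compound. Cyclohexene locants: C1 bears the ketone carbonyl, C2 is the vinylic CH, C5 bears the methyl group, C6 the 1-hydroxyethyl group.

Step 1
Reactants: 1 phloroglucinol; 2 ethyl 2-methyl-3-oxobutanoate
Product: 3 5,7-dihydroxy-3,4-dimethylcoumarin
Conditions: conc. H2SO4, 0 °C → rt
Reagents that add atoms: none
Why: Pechmann condensation (transesterification, ring closure at the ortho carbon, dehydration); the symmetry of phloroglucinol allows only one product.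

Step 2
Reactants: 3 5,7-dihydroxy-3,4-dimethylcoumarin
Product: 4 8-acetyl-5,7-dihydroxy-3,4-dimethylcoumarin
Conditions: AcCl, AlCl3, PhNO2, 70 °C
Reagents that add atoms: acetyl chloride CC(Cl)=O
Why: Friedel–Crafts acylation; C3 is blocked by methyl, and C8 is the position at which 5,7-dihydroxy-4-alkylcoumarins are expected to acylate preferentially, the product being held by the 7-OH···O=C hydrogen bond.

Step 3
Reactants: 4 8-acetyl-5,7-dihydroxy-3,4-dimethylcoumarin
Product: 5 8-acetyl-5,7-dihydroxy-3,4-dimethyl-6-(3-methylbut-2-enyl)coumarin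
Conditions: prenyl bromide, 10% aq. KOH, 0 °C → rt; then dilute HCl
Reagents that add atoms: 1-bromo-3-methylbut-2-ene CC(C)=CCBr
Why: C-alkylation of the phloroglucinol-type phenoxide in water, where solvation of oxygen favours attack through carbon; C6 is the only unsubstituted ring carbon.

Step 4
Reactants: 5 8-acetyl-5,7-dihydroxy-3,4-dimethyl-6-(3-methylbut-2-enyl)coumarin
Product: 6 8-acetyl-7-hydroxy-5-methoxy-3,4-dimethyl-6-(3-methylbut-2-enyl)coumarin
Conditions: MeI (1.1 equiv), K2CO3, acetone, rt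
Reagents that add atoms: iodomethane CI
Why: Williamson etherification; the 7-OH is tied up in a hydrogen bond to the C8 acetyl group, so the free 5-OH should be methylated.

Step 5
Reactants: 6 8-acetyl-7-hydroxy-5-methoxy-3,4-dimethyl-6-(3-methylbut-2-enyl)coumarin
Product: 7 8-acetyl-5-methoxy-7-(methoxymethoxy)-3,4-dimethyl-6-(3-methylbut-2-enyl)coumarin
Conditions: NaH, MOMCl, DMF, 0 °C → rt
Reagents that add atoms: chloromethyl methyl ether COCCl
Why: Williamson-type alkylation of the sodium phenoxide; the MOM ether masks the acidic, chelating phenol before enolate and cuprate chemistry.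

Step 6
Reactants: 7 8-acetyl-5-methoxy-7-(methoxymethoxy)-3,4-dimethyl-6-(3-methylbut-2-enyl)coumarin; 8 (S)-2-(tert-butyldimethylsilyloxy)propanal
Product: 11 8-[(2E,4S)-4-(tert-butyldimethylsilyloxy)pent-2-enoyl]-5-methoxy-7-(methoxymethoxy)-3,4-dimethyl-6-(3-methylbut-2-enyl)coumarin, via lithium aldolate 9 (not isolated), via aldol mesylate 10 (not isolated)
Conditions: LiN(SiMe3)2, THF, −78 °C; 8, −78 °C; MsCl then Et3N, −78 °C → rt
Reagents that add atoms: none
Why: Aldol addition of the kinetic lithium enolate of the methyl ketone, then mesylation and E1cB elimination (aldol condensation in two stages) should give the (E)-enone; the silyloxy-bearing centre of 8 is kept.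

Step 7
Reactants: 12 2-bromoprop-2-en-1-ol
Product: 13 2-bromo-3-(vinyloxy)prop-1-ene
Conditions: ethyl vinyl ether (excess), Hg(OAc)2 (10 mol%), reflux
Reagents that add atoms: ethyl vinyl ether CCOC=C
Why: Mercury-catalysed transfer vinylation (transetherification) of a primary allylic alcohol.

Step 8
Reactants: 13 2-bromo-3-(vinyloxy)prop-1-ene; 11 the (2E,4S)-enone
Product: 16 8-{(3S,4S)-4-(tert-butyldimethylsilyloxy)-3-[3-(vinyloxy)prop-1-en-2-yl]pentanoyl}-5-methoxy-7-(methoxymethoxy)-3,4-dimethyl-6-(3-methylbut-2-enyl)coumarin, via alkenyllithium 14 (not isolated), via lithium dialkenylcuprate 15 (not isolated)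
Conditions: 13 (2.2 equiv), t-BuLi (4.4 equiv), Et2O, −78 °C; CuI (1.1 equiv), −78 → −40 °C; 11, −78 → −30 °C; aq. NH4Cl
Reagents that add atoms: none
Why: Bromine–lithium exchange, transmetalation and cuprate 1,4-addition; on the modified Felkin–Anh model the cuprate should attack anti to the γ-silyloxy group, which sets the centre that becomes ring C6 (3S in 16).

Step 9
Reactants: 16 the allyl vinyl ether
Product: 18 8-{(6R)-6-[(1S)-1-(tert-butyldimethylsilyloxy)ethyl]-5-methylidenecyclohex-1-ene-1-carbonyl}-5-methoxy-7-(methoxymethoxy)-3,4-dimethyl-6-(3-methylbut-2-enyl)coumarin, via γ,δ-unsaturated aldehyde 17 (not isolated)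
Conditions: PhMe (0.02 M), 170 °C, sealed tube; cool to 60 °C, add Bn2NH·CF3CO2H (0.3 equiv), 60 °C, same flask
Reagents that add atoms: none
Why: Heating triggers the chair-like [3,3]-sigmatropic shift of the allyl vinyl ether, which joins the vinyl terminus to the allyl CH2 terminus (ring C3–C4) and unmasks aldehyde 17; its iminium ion with the ammonium salt is then attacked by the enol of the aryl ketone, and loss of the amine gives the C1=C2 enone. The closest known reaction types are the aliphatic Claisen rearrangement and the ammonium-salt-mediated intramolecular aldol condensation of keto aldehydes to 1-acylcycloalkenes. The one ring closure is a 6-(enolexo)-exo-trig aldol followed by dehydration. No stereocentre is created: C6 and the carbinol carbon are carried unchanged, and C5 is left as an exocyclic methylene for step 10. The step needs the ketone α-carbon, not the aldehyde α-carbon, to be the nucleophile; the doubly ortho-substituted aryl ketone is a poor electrophile and the acidic catalyst holds the aldehyde as an iminium electrophile, and the weak acid and moderate temperature are chosen to keep the 1,1-disubstituted alkene exocyclic.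

Step 10
Reactants: 18 the methylidene cyclohexenyl ketone
Product: 19 8-{(5R,6R)-6-[(1S)-1-(tert-butyldimethylsilyloxy)ethyl]-5-methylcyclohex-1-ene-1-carbonyl}-5-methoxy-7-(methoxymethoxy)-3,4-dimethyl-6-(3-methylbut-2-enyl)coumarin
Conditions: H2 (1 atm), RhCl(PPh3)3 (10 mol%), PhH, rt
Reagents that add atoms: none
Why: Homogeneous hydrogenation should reduce the 1,1-disubstituted alkene ahead of the trisubstituted prenyl and enone alkenes, and should add H2 to the face opposite the C6 side chain (held pseudoaxial by allylic strain against the C1 acyl group and the methylidene), so the new methyl group ends up cis to it (5R).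

Step 11
Reactants: 19 the protected cis-cyclohexenyl ketone
Product: 20 7-hydroxy-8-{(5R,6R)-6-[(1S)-1-hydroxyethyl]-5-methylcyclohex-1-ene-1-carbonyl}-5-methoxy-3,4-dimethyl-6-(3-methylbut-2-enyl)coumarin
Conditions: HCl (3 M aq.)/MeOH 1:10, rt
Reagents that add atoms: none
Why: Acid-catalysed methanolysis of the aryl MOM acetal (assisted by the ortho carbonyl group) and of the secondary silyl ether; conditions this mild should leave the prenyl group and the enone untouched.

Compound list
1 | phloroglucinol | Oc1cc(O)cc(O)c1 | starting material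
2 | ethyl 2-methyl-3-oxobutanoate | CCOC(=O)C(C)C(C)=O | starting material
3 | 5,7-dihydroxy-3,4-dimethylcoumarin | Cc1c(C)c2c(O)cc(O)cc2oc1=O | intermediate
4 | 8-acetyl-5,7-dihydroxy-3,4-dimethylcoumarin | CC(=O)c1c(O)cc(O)c2c(C)c(C)c(=O)oc12 | intermediate
5 | 8-acetyl-5,7-dihydroxy-3,4-dimethyl-6-(3-methylbut-2-enyl)coumarin | CC(=O)c1c(O)c(CC=C(C)C)c(O)c2c(C)c(C)c(=O)oc12 | intermediate
6 | 8-acetyl-7-hydroxy-5-methoxy-3,4-dimethyl-6-(3-methylbut-2-enyl)coumarin | CC(=O)c1c(O)c(CC=C(C)C)c(OC)c2c(C)c(C)c(=O)oc12 | intermediate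
7 | 8-acetyl-5-methoxy-7-(methoxymethoxy)-3,4-dimethyl-6-(3-methylbut-2-enyl)coumarin | CC(=O)c1c(OCOC)c(CC=C(C)C)c(OC)c2c(C)c(C)c(=O)oc12 | intermediate
8 | (S)-2-(tert-butyldimethylsilyloxy)propanal | C[C@H](O[Si](C)(C)C(C)(C)C)C=O | starting material
9 | lithium aldolate of 7 and 8 (mixture at the new carbinol carbon, 4S) | C[C@H](O[Si](C)(C)C(C)(C)C)C([O-])CC(=O)c1c(OCOC)c(CC=C(C)C)c(OC)c2c(C)c(C)c(=O)oc12.[Li+] | intermediate
10 | methanesulfonate of the aldol (mixture at the sulfonate carbon, 4S) | C[C@H](O[Si](C)(C)C(C)(C)C)C(OS(C)(=O)=O)CC(=O)c1c(OCOC)c(CC=C(C)C)c(OC)c2c(C)c(C)c(=O)oc12 | intermediate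
11 | 8-[(2E,4S)-4-(tert-butyldimethylsilyloxy)pent-2-enoyl]-5-methoxy-7-(methoxymethoxy)-3,4-dimethyl-6-(3-methylbut-2-enyl)coumarin | C[C@H](O[Si](C)(C)C(C)(C)C)/C=C/C(=O)c1c(OCOC)c(CC=C(C)C)c(OC)c2c(C)c(C)c(=O)oc12 | intermediate
12 | 2-bromoprop-2-en-1-ol | OCC(Br)=C | starting material
13 | 2-bromo-3-(vinyloxy)prop-1-ene | C=COCC(Br)=C | intermediate
14 | [3-(vinyloxy)prop-1-en-2-yl]lithium | [Li]C(=C)COC=C | intermediate
15 | lithium bis[3-(vinyloxy)prop-1-en-2-yl]cuprate | [Li+].C=COCC(=C)[Cu-]C(=C)COC=C | intermediate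
16 | 8-{(3S,4S)-4-(tert-butyldimethylsilyloxy)-3-[3-(vinyloxy)prop-1-en-2-yl]pentanoyl}-5-methoxy-7-(methoxymethoxy)-3,4-dimethyl-6-(3-methylbut-2-enyl)coumarin | C[C@H](O[Si](C)(C)C(C)(C)C)[C@@H](CC(=O)c1c(OCOC)c(CC=C(C)C)c(OC)c2c(C)c(C)c(=O)oc12)C(=C)COC=C | intermediate
17 | 8-[(3S,4S)-4-(tert-butyldimethylsilyloxy)-3-(5-oxopent-1-en-2-yl)pentanoyl]-5-methoxy-7-(methoxymethoxy)-3,4-dimethyl-6-(3-methylbut-2-enyl)coumarin | C[C@H](O[Si](C)(C)C(C)(C)C)[C@@H](CC(=O)c1c(OCOC)c(CC=C(C)C)c(OC)c2c(C)c(C)c(=O)oc12)C(=C)CCC=O | intermediate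
18 | 8-{(6R)-6-[(1S)-1-(tert-butyldimethylsilyloxy)ethyl]-5-methylidenecyclohex-1-ene-1-carbonyl}-5-methoxy-7-(methoxymethoxy)-3,4-dimethyl-6-(3-methylbut-2-enyl)coumarin | COc1c(CC=C(C)C)c(OCOC)c(C(=O)C2=CCCC(=C)[C@H]2[C@H](C)O[Si](C)(C)C(C)(C)C)c2oc(=O)c(C)c(C)c12 | intermediate
19 | 8-{(5R,6R)-6-[(1S)-1-(tert-butyldimethylsilyloxy)ethyl]-5-methylcyclohex-1-ene-1-carbonyl}-5-methoxy-7-(methoxymethoxy)-3,4-dimethyl-6-(3-methylbut-2-enyl)coumarin | COc1c(CC=C(C)C)c(OCOC)c(C(=O)C2=CCC[C@@H](C)[C@H]2[C@H](C)O[Si](C)(C)C(C)(C)C)c2oc(=O)c(C)c(C)c12 | intermediate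
20 | 7-hydroxy-8-{(5R,6R)-6-[(1S)-1-hydroxyethyl]-5-methylcyclohex-1-ene-1-carbonyl}-5-methoxy-3,4-dimethyl-6-(3-methylbut-2-enyl)coumarin | COc1c(CC=C(C)C)c(O)c(C(=O)C2=CCC[C@@H](C)[C@H]2[C@H](C)O)c2oc(=O)c(C)c(C)c12 | target

Total step count: 11. Longest linear sequence: 10 steps (steps 1–6 and 8–11; step 7 is a one-step side branch).

Steps most likely to fail

Step 9. The condensation stage may take the wrong course: the aldehyde may react through its own α-carbon, the iminium ion may be captured by the 1,1-disubstituted alkene, or the exocyclic double bond may drift into conjugation. The vinyl ether may also be lost before the sigmatropic shift is complete. The fallback keeps the thermal Claisen shift for C3–C4 but closes C1=C2 by metathesis. It sets out from 16 and returns at 18. Compound 16 is heated alone (PhMe, 170 °C) and aldehyde 17 is isolated. Wittig methylenation (Ph3PCH3Br, KOt-Bu, THF, −78 → 0 °C) should give the terminal alkene 8-[(3S,4S)-4-(tert-butyldimethylsilyloxy)-3-(hexa-1,5-dien-2-yl)pentanoyl]-5-methoxy-7-(methoxymethoxy)-3,4-dimethyl-6-(3-methylbut-2-enyl)coumarin F1. α-Methylenation of the ketone (paraformaldehyde, N-methylanilinium trifluoroacetate, THF, reflux) should give the α-methylene ketone F2. Ring-closing metathesis (second-generation Grubbs catalyst, CH2Cl2, 40 °C) between the enone methylene and the terminal vinyl group should then give 18.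

Step 8. The lithiated allyl ether may undergo β-elimination to allene before transmetalation, or the 1,4-addition may show too little anti facial selectivity. The fallback replaces organolithium and cuprate chemistry by a rhodium-catalysed conjugate addition under catalyst control. It sets out from 13 (with 11) and returns at 16. Miyaura borylation of 13 (B2pin2, PdCl2(dppf), KOPh, PhMe, 50 °C) should give 4,4,5,5-tetramethyl-2-[3-(vinyloxy)prop-1-en-2-yl]-1,3,2-dioxaborolane F3. Hayashi–Miyaura addition of F3 to 11 ([Rh(cod)Cl]2, the matched BINAP enantiomer, KOH, dioxane/H2O, 60 °C) should give 16.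

Step 3. O-alkylation and double alkylation of the polyphenoxide may compete, leaving little of the C6-prenyl compound. The fallback brings in the prenyl group by cross-coupling. It sets out from 4 and returns at 7. Selective methylation of the free 5-OH (MeI, K2CO3, acetone) should give 8-acetyl-7-hydroxy-5-methoxy-3,4-dimethylcoumarin F4. Iodination at the only free ring carbon (N-iodosuccinimide, cat. CF3CO2H, MeCN) should give 8-acetyl-7-hydroxy-6-iodo-5-methoxy-3,4-dimethylcoumarin F5. Protection (NaH, MOMCl, DMF) should give 8-acetyl-6-iodo-5-methoxy-7-(methoxymethoxy)-3,4-dimethylcoumarin F6. Stille coupling with tributyl(3-methylbut-2-enyl)stannane (Pd(PPh3)4, DMF, 90 °C) should give 7.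

Further compounds
F1 | step 9 | 8-[(3S,4S)-4-(tert-butyldimethylsilyloxy)-3-(hexa-1,5-dien-2-yl)pentanoyl]-5-methoxy-7-(methoxymethoxy)-3,4-dimethyl-6-(3-methylbut-2-enyl)coumarin | C[C@H](O[Si](C)(C)C(C)(C)C)[C@@H](CC(=O)c1c(OCOC)c(CC=C(C)C)c(OC)c2c(C)c(C)c(=O)oc12)C(=C)CCC=C
F2 | step 9 | 8-[(3R,4S)-4-(tert-butyldimethylsilyloxy)-3-(hexa-1,5-dien-2-yl)-2-methylidenepentanoyl]-5-methoxy-7-(methoxymethoxy)-3,4-dimethyl-6-(3-methylbut-2-enyl)coumarin | C[C@H](O[Si](C)(C)C(C)(C)C)[C@@H](C(=C)C(=O)c1c(OCOC)c(CC=C(C)C)c(OC)c2c(C)c(C)c(=O)oc12)C(=C)CCC=C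
F3 | step 8 | 4,4,5,5-tetramethyl-2-[3-(vinyloxy)prop-1-en-2-yl]-1,3,2-dioxaborolane | C=COCC(=C)B1OC(C)(C)C(C)(C)O1
F4 | step 3 | 8-acetyl-7-hydroxy-5-methoxy-3,4-dimethylcoumarin | CC(=O)c1c(O)cc(OC)c2c(C)c(C)c(=O)oc12
F5 | step 3 | 8-acetyl-7-hydroxy-6-iodo-5-methoxy-3,4-dimethylcoumarin | CC(=O)c1c(O)c(I)c(OC)c2c(C)c(C)c(=O)oc12
F6 | step 3 | 8-acetyl-6-iodo-5-methoxy-7-(methoxymethoxy)-3,4-dimethylcoumarin | CC(=O)c1c(OCOC)c(I)c(OC)c2c(C)c(C)c(=O)oc12
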